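Slowness is what I count in this flask: holding protic impurity at its charge in my reckoning, I let free monomer leak to uncatalysed product and quenched substrate at a combined constant of 0.0104 s⁻¹, slower than the 0.236 s⁻¹ at which it enters chains with the whole initiator charge standing as living ends.

free monomer 0.082 M; protic impurity 0.0164 M; initiator 0.48 mol%; time 1.0 min

    free monomer → uncatalysed product (k1 = 0.0052 s⁻¹)
    monomer in chains + living end → free monomer + living end, rate k2*[living end] as long as [monomer in chains] is above zero (k2 = 17 s⁻¹)
    protic impurity + free monomer → quenched substrate (k3 = 0.32 L mol⁻¹ s⁻¹)
    free monomer + initiator → living end + monomer in chains (k4 = 2.1 L mol⁻¹ s⁻¹)
    free monomer + living end → monomer in chains + living end, rate k5*[living end]*[free monomer] (k5 = 600 L mol⁻¹ s⁻¹)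

* whether the average number of monomer units in a chain (chains begun, living or dead) reaches 70 by 1.0 min (no / yes)
* average number of monomer units in a chain (chains begun, living or dead) at 1.0 min

- the average divides the monomer in chains by the number of chains begun, living and dead together
- run time (flask): 1.0 min

At the start each living end adds 49.2 s⁻¹ and sheds 17 s⁻¹. Adding slows as free monomer enters chains, and net growth ends once adding has fallen by a factor of 2.89, which leaves 34.6% of the charge standing as free monomer (the equilibrium monomer concentration) and 65.4% available to chains. Over 1.0 min the leaks replace this standing free monomer 0.627 times, the leak turnovers. Since uptake into chains outpaces leaking, I let the chains pay for each turnover with one standing portion. Initiator meanwhile turns over 3.57 times, so nearly all of it has begun chains. Dividing the monomer in chains by the chains begun, counted as the whole initiator charge, I commit to 91.2 units, and my answer on reaching the wanted length is yes.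

The forecast also says yes and puts the average at 85, lower than my figure, expecting a peak before “the slow leaks erode it”.

The simulation gives yes, at 0.0754 min, and 92.6 at 1.0 min. At 0.497 min this flask's free monomer enters chains 42 times as fast as it goes to uncatalysed product, while monomer in chains is made at 0.968 of the rate at which it is used, each step taken net. At 1.00 min the uncatalysed product and quenched substrate of this flask together come to 0.681 of the free monomer then standing, against my 0.627 leak turnovers. With half the protic impurity, the leak turnovers come to 0.469, which gives 103 units, and that run reads 102.

Its constants are assumed, and the outcome is calculated.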